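At a fixed loading of 2 mol% of free catalyst, the percent curve nearly holds still between two concentrations: the dawn run at 0.030 M and the spring run at 0.040 M stand at 16.6% and 17.4% after 12.0 min, with a scatter of 0.5 percentage points.

| setting | dawn | spring | gamma | alpha | epsilon | zeta |
|---|---|---|---|---|---|---|
| substrate | 0.030 M | 0.040 M | 0.020 M | 0.020 M | 0.020 M | 0.020 M |
| reagent | 1 equiv | 1 equiv | 1.00 equiv | 1.00 equiv | 1.00 equiv | 1.00 equiv |
| free catalyst | 2 mol% | 2 mol% | 1 mol% | 1.2 mol% | 2 mol% | 0.5 mol% |
| remark | run made earlier | run made earlier |  |  |  |  |
| time |  |  | 1.0 h | 1.0 h | 1.0 h | 1.0 h |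

| run | time / min | product / % |
|---|---|---|
| dawn | 0.833 | 0.8 |
| dawn | 2.50 | 3.4 |
| dawn | 4.00 | 6.0 |
| dawn | 6.00 | 6.9 |
| dawn | 10.0 | 13.0 |
| dawn | 12.0 | 16.6 |
| spring | 0.833 | 0.6 |
| spring | 2.50 | 3.2 |
| spring | 4.00 | 6.1 |
| spring | 6.00 | 8.3 |
| spring | 10.0 | 14.9 |
| spring | 12.0 | 17.4 |

(each reading ± 0.5 percentage points)

- ranking by amount of product, in percent of the substrate charged, from high to low, at 1.0 h (gamma / alpha / epsilon / zeta)
- the amount of product, in percent of the substrate charged of the flask you put first, at 1.0 h
- the amount of product, in percent of the substrate charged of the flask you put last, at 1.0 h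

The quick number is read here on one scale, the exposure l·t, with l the loading as a fraction of the substrate. This reply's own reckoning assumes that the rate follows the loading, which stays untested in the two runs, and that it falls with the fraction of substrate left. Concentration then drops out of the reckoning, as it nearly does between the two runs:

c(substrate) = charged c(substrate) · exp(−κ·l·t)

From the last readings of both runs, with reacted substrate counted as product, comes the exposure constant κ = 0.776 /min, the logarithm of charged over left per unit of exposure. At 1.0 h it gives:

zeta: 20.8%
gamma: 37.2%
alpha: 42.8%
epsilon: 60.6%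

These flasks stand at 0.020 M, below both runs, so the reckoning extrapolates in concentration as well as in time.

The forecast gives epsilon > alpha > gamma > zeta, with 83% for epsilon and 21% for zeta, on the reading “a saturated catalyst: zero order in substrate and reagent”. It shares this reckoning's order and its figure for zeta, but parts from it at epsilon.

The flasks give epsilon > alpha > gamma > zeta, with 60.4% in epsilon and 18.2% in zeta, against 60.6% and 20.8% from κ.

    catalyst intermediate A ⇌ by-product + catalyst intermediate B (K = 0.0150 M, k = 1.70 /min)
    catalyst intermediate C → free catalyst + product (k = 1.90 /min)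
    reagent + free catalyst ⇌ catalyst intermediate A (K = 98.0 /M, k = 1400 /M/min)
    substrate + catalyst intermediate B → catalyst intermediate C (k = 440 /M/min)

At the equal exposure 0.300 min, gamma at 0.500 h holds 18.0% product and zeta at 1.00 h holds 18.2%. A flask like zeta but with 0.2 mol% of free catalyst gives 7.49% product, against 8.89% from κ. In zeta at 1.00 h, substrate has a half-life of 3.2 h by its step with catalyst intermediate B, far longer than the 0.41 min of catalyst intermediate A by its forward step alone. At that time in zeta, catalyst intermediate A, the largest resting state, holds 36.1% of the catalyst charged.

Readings and results were generated by integration on assumed constants; the scatter is artificial.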